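**Retrosynthetic overview**
- Target ⇐ global O‑demethylation of the 6,8‑dimethoxy lactone.
- Ring B (δ‑lactone) and the C4–C4a bond ⇐ one operation: nickel‑catalysed radical cross‑electrophile coupling of methyl 2‑bromo‑4,6‑dimethoxybenzoate with the terminal (R)‑epoxide of the complete, unprotected side chain (epoxide → iodohydrin → primary β‑hydroxyalkyl radical → aryl–CH2 bond), then lactonisation; C3 (R) is carried over from the epoxide.
- Aryl bromide ⇐ ester‑directed ortho C–H borylation/bromodeboronation of methyl 2,4‑dimethoxybenzoate ⇐ Kolbe–Schmitt carboxylation of resorcinol.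
- Epoxy alcohol ⇐ cross‑metathesis/hydrogenation of (R)‑1,2‑epoxy‑5‑hexene with (S)‑non‑8‑en‑3‑ol ⇐ (S)‑1,2‑epoxybutane + pent‑4‑enyl Grignard reagent; the side‑chain carbinol (S) is carried over from that epoxide.
- Ring order: ring A (arene) is present from the start; ring B is closed in the coupling step, last but one.

Assumption: the two epoxides are bought as single enantiomers (≥98% ee), and a telescoped one‑pot sequence counts as one step.

**Step 1**
Reactants: 1 resorcinol (benzene‑1,3‑diol)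
Product: 2 2,4‑dihydroxybenzoic acid
Conditions: KHCO3 (5 equiv), H2O, CO2 stream, 100 °C, 3 h; then conc. HCl, 0 °C
Reagents that add atoms: carbon dioxide, O=C=O (supplied as gas and as potassium hydrogen carbonate, [K+].OC(=O)[O-])
Why: Kolbe–Schmitt carboxylation; the resorcinol anion takes up CO2 at C4 (ortho to one OH, para to the other), the classical preparation of β‑resorcylic acid.

**Step 2**
Reactants: 2 2,4‑dihydroxybenzoic acid
Product: 3 methyl 2,4‑dimethoxybenzoate
Conditions: Me2SO4 (3.5 equiv), K2CO3 (4.5 equiv), acetone, reflux, 16 h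
Reagents that add atoms: dimethyl sulfate, COS(=O)(=O)OC
Why: exhaustive O‑methylation (Williamson ether synthesis plus carboxylate alkylation) caps both phenols and gives the ester that directs the next C–H step and later serves as the lactone acyl donor.

**Step 3**
Reactants: 3 methyl 2,4‑dimethoxybenzoate
Product: 5 methyl 2‑bromo‑4,6‑dimethoxybenzoate, via aryl boronate 4 (not isolated)
Conditions: [Ir(OMe)(cod)]2 (1.5 mol%), P[3,5‑(CF3)2C6H3]3 (6 mol%), B2pin2 (1.1 equiv), octane, 80 °C, 16 h; evaporate; then CuBr2 (3 equiv), MeOH/H2O 1:1, 80 °C, 8 h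
Reagents that add atoms: bis(pinacolato)diboron, CC1(C)OB(OC1(C)C)B1OC(C)(C)C(C)(C)O1 (boryl group held only in intermediate 4); copper dibromide, Br[Cu]Br (bromine)
Why: carbonyl‑directed iridium‑catalysed ortho C–H borylation (the ester C=O delivers the monophosphine iridium boryl to C6, the only ortho C–H) followed by copper‑mediated bromodeboronation, which replaces boron by bromine at the same carbon.

**Step 4**
Reactants: 6 5‑bromopent‑1‑ene; 7 (2S)‑2‑ethyloxirane [(S)‑1,2‑epoxybutane]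
Product: 9 (3S)‑non‑8‑en‑3‑ol, via Grignard reagent 8 (not isolated)
Conditions: 6 (1.3 equiv), Mg, THF, 40 °C; then 7 (1.0 equiv), CuBr·SMe2 (5 mol%), −30 → 0 °C; aq. NH4Cl
Reagents that add atoms: magnesium, [Mg] (held only in intermediate 8)
Why: copper‑catalysed SN2 opening of a terminal epoxide by a Grignard reagent at the CH2 carbon; the carbinol carbon is not touched, so the (S) configuration of 7 is retained.

**Step 5**
Reactants: 9 (3S)‑non‑8‑en‑3‑ol; 10 (2R)‑2‑(but‑3‑en‑1‑yl)oxirane [(R)‑1,2‑epoxy‑5‑hexene]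
Product: 12 (3S)‑11‑[(2R)‑oxiran‑2‑yl]undecan‑3‑ol, via alkene 11 (not isolated)
Conditions: 10 (2.5 equiv), second‑generation Grubbs catalyst RuCl2(=CHPh)(PCy3)(H2IMes) (3 mol%), CH2Cl2, 40 °C, 12 h; then PtO2 (5 mol%), H2 (1 atm), rt, 2 h
Reagents that add atoms: none
Why: olefin cross‑metathesis of two terminal alkenes (ethene is lost), then hydrogenation of the new E/Z alkene in the same pot; neither stereocentre takes part, and the free alcohol and the non‑allylic terminal epoxide tolerate both catalysts.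

**Step 6**
Reactants: 5 methyl 2‑bromo‑4,6‑dimethoxybenzoate; 12 (3S)‑11‑[(2R)‑oxiran‑2‑yl]undecan‑3‑ol
Product: 15 (3R)‑3‑[(9S)‑9‑hydroxyundecyl]‑6,8‑dimethoxy‑3,4‑dihydro‑1H‑isochromen‑1‑one, via iodohydrin 13 (not isolated), via hydroxy ester 14 (not isolated)
Conditions: 5 (1.3 equiv), 12 (1.0 equiv), NiCl2(dme) (10 mol%), 2,2'‑bipyridine (10 mol%), NaI (0.5 equiv), Et3N·HCl (1.0 equiv), Mn powder (2 equiv), DMPU, 30 °C, 24 h; work‑up; then p‑TsOH·H2O (10 mol%), toluene, 60 °C, 2 h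
Reagents that add atoms: sodium iodide, [Na+].[I-] (iodine held only in intermediate 13)
Why: nickel‑catalysed reductive cross‑electrophile coupling of an aryl bromide with an epoxide under iodide co‑catalysis: iodide and Et3N·HCl open 12 at the terminal carbon to 13, halogen abstraction gives the primary β‑hydroxyalkyl radical, the aryl–nickel (divalent) species from 5 captures it and reductive elimination from trivalent nickel makes the C4–C4a bond, after which acid closes ring B from 14; the radical sits on CH2, so the adjacent C3–O stereocentre from 10 is never broken and stays (R).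

**Step 7**
Reactants: 15 (3R)‑3‑[(9S)‑9‑hydroxyundecyl]‑6,8‑dimethoxy‑3,4‑dihydro‑1H‑isochromen‑1‑one
Product: 16 (3R)‑6,8‑dihydroxy‑3‑[(9S)‑9‑hydroxyundecyl]‑3,4‑dihydro‑1H‑isochromen‑1‑one
Conditions: BBr3 (5 equiv), CH2Cl2, −78 → 0 °C, 3 h; aq. NaHCO3
Reagents that add atoms: none
Why: Lewis‑acid cleavage of aryl methyl ethers (BBr3 demethylation); at or below 0 °C the secondary alcohol is held as a borate and the lactone as a boron complex, both released on aqueous work‑up, and no stereocentre is touched.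

**Compound list**
1 | resorcinol (benzene‑1,3‑diol) | Oc1cccc(O)c1 | starting material
2 | 2,4‑dihydroxybenzoic acid | OC(=O)c1ccc(O)cc1O | intermediate
3 | methyl 2,4‑dimethoxybenzoate | COC(=O)c1ccc(OC)cc1OC | intermediate
4 | methyl 2,4‑dimethoxy‑6‑(4,4,5,5‑tetramethyl‑1,3,2‑dioxaborolan‑2‑yl)benzoate | COC(=O)c1c(B2OC(C)(C)C(C)(C)O2)cc(OC)cc1OC | intermediate
5 | methyl 2‑bromo‑4,6‑dimethoxybenzoate | COC(=O)c1c(Br)cc(OC)cc1OC | intermediate
6 | 5‑bromopent‑1‑ene | BrCCCC=C | starting material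
7 | (2S)‑2‑ethyloxirane [(S)‑1,2‑epoxybutane] | CC[C@H]1CO1 | starting material
8 | pent‑4‑en‑1‑ylmagnesium bromide | C=CCCC[Mg]Br | intermediate
9 | (3S)‑non‑8‑en‑3‑ol | CC[C@H](O)CCCCC=C | intermediate
10 | (2R)‑2‑(but‑3‑en‑1‑yl)oxirane [(R)‑1,2‑epoxy‑5‑hexene] | C=CCC[C@@H]1CO1 | starting material
11 | (3S)‑11‑[(2R)‑oxiran‑2‑yl]undec‑8‑en‑3‑ol (E/Z mixture) | CC[C@H](O)CCCCC=CCC[C@@H]1CO1 | intermediate
12 | (3S)‑11‑[(2R)‑oxiran‑2‑yl]undecan‑3‑ol | CC[C@H](O)CCCCCCCC[C@@H]1CO1 | intermediate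
13 | (2R,11S)‑1‑iodotridecane‑2,11‑diol | CC[C@H](O)CCCCCCCC[C@@H](O)CI | intermediate
14 | methyl 2‑[(2R,11S)‑2,11‑dihydroxytridecyl]‑4,6‑dimethoxybenzoate | CC[C@H](O)CCCCCCCC[C@@H](O)Cc1cc(OC)cc(OC)c1C(=O)OC | intermediate
15 | (3R)‑3‑[(9S)‑9‑hydroxyundecyl]‑6,8‑dimethoxy‑3,4‑dihydro‑1H‑isochromen‑1‑one | CC[C@H](O)CCCCCCCC[C@@H]1Cc2cc(OC)cc(OC)c2C(=O)O1 | intermediate
16 | (3R)‑6,8‑dihydroxy‑3‑[(9S)‑9‑hydroxyundecyl]‑3,4‑dihydro‑1H‑isochromen‑1‑one | CC[C@H](O)CCCCCCCC[C@@H]1Cc2cc(O)cc(O)c2C(=O)O1 | target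

**Totals**
Total step count: 7. Longest linear sequence: 5 steps (steps 1, 2, 3, 6, 7).

**Three steps most likely to fail, with fallbacks**

Step 6. The electron‑rich, ortho‑substituted bromide 5 may add slowly to zerovalent nickel. Hydrodebromination back to 3, biaryl formation and some opening of the epoxide at the internal carbon are the expected side paths. The fallback sets out from 3 (with 12) and comes back at 15. Compound 3 is saponified (LiOH, THF/H2O, 50 °C) to 2,4‑dimethoxybenzoic acid F1. F1 is then coupled with 12 by carboxylate‑directed ortho C–H alkylation under divalent palladium catalysis (Pd(OAc)2, N‑acetyl‑tert‑leucine, KOAc, HFIP, 75 °C). The aryl–palladium species opens the epoxide at CH2 in an SN2 manner, so the carbinol carbon keeps its configuration, and the hydroxy acid lactonises to 15. This path also makes step 3 unnecessary.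

Step 3. With the arene as limiting reagent the directed borylation may stall, and CuBr2 may brominate the electron‑rich ring beside the boron‑bearing carbon. The fallback sets out from 1 and comes back at 5. Resorcinol is methylated (Me2SO4, K2CO3, acetone) to 1,3‑dimethoxybenzene F2. Sterically controlled C–H borylation ([Ir(OMe)(cod)]2, 4,4'‑di‑tert‑butyl‑2,2'‑bipyridine, B2pin2, THF, 80 °C) gives 2‑(3,5‑dimethoxyphenyl)‑4,4,5,5‑tetramethyl‑1,3,2‑dioxaborolane F3. CuBr2 in MeOH/H2O converts it to 1‑bromo‑3,5‑dimethoxybenzene F4. Vilsmeier–Haack formylation (POCl3, DMF, 90 °C) para to one methoxy group gives 2‑bromo‑4,6‑dimethoxybenzaldehyde F5. Pinnick oxidation (NaClO2, NaH2PO4, 2‑methylbut‑2‑ene, t‑BuOH/H2O) gives 2‑bromo‑4,6‑dimethoxybenzoic acid F6, and MeI/K2CO3 in DMF gives 5.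

Step 7. BBr3 may convert the side‑chain secondary alcohol into a bromide or open the lactone. The fallback sets out from 15 and comes back at 16. The alcohol is acetylated (Ac2O, pyridine, DMAP) to (3S)‑11‑[(3R)‑6,8‑dimethoxy‑1‑oxo‑3,4‑dihydro‑1H‑isochromen‑3‑yl]undecan‑3‑yl acetate F7. Demethylation (BBr3, CH2Cl2, −78 → −20 °C) gives (3S)‑11‑[(3R)‑6,8‑dihydroxy‑1‑oxo‑3,4‑dihydro‑1H‑isochromen‑3‑yl]undecan‑3‑yl acetate F8. Acidic methanolysis (HCl in MeOH, 40 °C) removes the acetate and gives 16.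

**Further compounds**
F1 | step 6 | 2,4‑dimethoxybenzoic acid | COc1ccc(C(=O)O)c(OC)c1
F2 | step 3 | 1,3‑dimethoxybenzene | COc1cccc(OC)c1
F3 | step 3 | 2‑(3,5‑dimethoxyphenyl)‑4,4,5,5‑tetramethyl‑1,3,2‑dioxaborolane | COc1cc(OC)cc(B2OC(C)(C)C(C)(C)O2)c1
F4 | step 3 | 1‑bromo‑3,5‑dimethoxybenzene | COc1cc(Br)cc(OC)c1
F5 | step 3 | 2‑bromo‑4,6‑dimethoxybenzaldehyde | COc1cc(Br)c(C=O)c(OC)c1
F6 | step 3 | 2‑bromo‑4,6‑dimethoxybenzoic acid | COc1cc(Br)c(C(=O)O)c(OC)c1
F7 | step 7 | (3S)‑11‑[(3R)‑6,8‑dimethoxy‑1‑oxo‑3,4‑dihydro‑1H‑isochromen‑3‑yl]undecan‑3‑yl acetate | CC[C@H](OC(C)=O)CCCCCCCC[C@@H]1Cc2cc(OC)cc(OC)c2C(=O)O1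
F8 | step 7 | (3S)‑11‑[(3R)‑6,8‑dihydroxy‑1‑oxo‑3,4‑dihydro‑1H‑isochromen‑3‑yl]undecan‑3‑yl acetate | CC[C@H](OC(C)=O)CCCCCCCC[C@@H]1Cc2cc(O)cc(O)c2C(=O)O1
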